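**The leftover.** I look first at the partner charged beyond the protic impurity, in these flasks.

common to all: substrate 2.0 × 10⁻⁴ M; protic impurity 0.200 mM; free catalyst 12 µM; time 2.0 min
- Tuesday's: partner 0.220 mM (fed, over 1.0 min)
- Monday's: partner 0.290 mM (fed, over 1.0 min)

    partner + free catalyst ⇌ catalyst intermediate A (K1 = 791 M⁻¹, k1 = 2.44 × 10⁵ M⁻¹ s⁻¹)
    catalyst intermediate A ⇌ released group + catalyst intermediate B (K2 = 1.65 × 10⁻⁴ M, k2 = 2.10 s⁻¹)
    substrate + catalyst intermediate B ⇌ catalyst intermediate C (K3 = 2730 M⁻¹, k3 = 7340 M⁻¹ s⁻¹)
    catalyst intermediate C → catalyst intermediate D (k4 = 2.59 s⁻¹)
    catalyst intermediate D → free catalyst + target (k5 = 3.70 s⁻¹)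
    partner + released group ⇌ idle adduct, settled at all times (K6 = 7000 M⁻¹)
    partner + protic impurity → quenched reagent (k7 = 834 M⁻¹ s⁻¹)

- for released group the idle adduct is counted in
- run time (Tuesday's): 2.0 min

* part of the substrate that has reacted at the end, Tuesday's
* part of the substrate that has reacted at the end, Monday's
* what raising the concentration of partner from its lowest to its highest value here does to the part of the substrate that has reacted (changes below 5 percentage points count as none) (it rises / no change / it falls)

**First guess.** Tuesday's charge exceeds the impurity by 0.0200 mM, Monday's by 0.0900 mM. If the impurity ate first, those leftovers would become target: 10.0 % and 45.0 % of the substrate. But the catalyst takes partner from the start, so Tuesday's figure is too low.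

**Frozen catalyst.** So I freeze the free catalyst at its charge. Even the whole Tuesday's charge, times the equilibrium constant of the first step, gives only 0.174. Intermediate A also falls back at 308 s⁻¹, faster than it goes on at 2.10 s⁻¹. Partner therefore enters the cycle with a first-order constant 0.0199 s⁻¹. The impurity takes partner with the rate constant of step 7 times H, where H is the impurity concentration, and that is 0.167 s⁻¹ at the charge, larger than the entry constant.

**The crossover.** Both routes are proportional to partner, so partner cancels from their ratio. I define the crossover level g, the impurity concentration at which both routes run equally fast: 0.0239 mM. Then g/H is a selectivity factor. With the catalyst frozen and no return of released group, each halving of H sends 0.0166 mM of partner into the cycle.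

**Tuesday's estimate.** Neglecting the partner still free at the end, partner entering equals the leftover plus the impurity still standing. I try H down by a factor 7. The rule gives 0.0465 mM, the balance 0.0486 mM, so the trial nearly fits. That is 23.3 % of the substrate.

**An objection.** Released group takes intermediate B back. At that level the return runs at 0.592 s⁻¹, against 0.720 s⁻¹ onward, and at the start there is no return. Taking the mean of the shares at the start and at that level, I reckon that 77.4 % of what enters goes on, so I commit to 18.0 % for Tuesday's.

**Another objection.** Time may cut this short. At that impurity level, Tuesday's partner has a half-life of 15.8 s, well inside the time after the feed. Monday's impurity falls further, and then the half-life nears 34.8 s, longer with the return. So I expect part of Monday's leftover to stand unused at the end. I commit to a span from 22.5 % to 45.0 % for Monday's, and, from its middle, a rise.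

**The forecast.** It gives 18 % (13 % to 24 %) for Tuesday's and 30 % (22 % to 39 %) for Monday's, and says it rises, since “Monday's leaves a clear excess of partner that keeps the cycle running after the feed ends”. My Tuesday's figure matches its value, and its Monday's value lies inside my span.

**The flask.** The simulation gives 17.8 % for Tuesday's and 28.2 % for Monday's: it rises, by 10 percentage points. Tuesday's keeps 12 % of its impurity at the end. With g, the frozen rule reckons 0.0515 mM of partner entered in Tuesday's, and the substrate reacted is 0.0355 mM, which is 69.0 % of that reckoning. A neighbour of Tuesday's with a quarter of the substrate keeps 8.2 % of its impurity. There the rule reckons 0.0598 mM entered against 0.0229 mM of substrate reacted, which is 38.4 % of that reckoning.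

The constants are made up; no experiment stands behind them.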